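(The data stem from a simulated flask on assumed constants, noise included.)

At the last teal reading, charge minus target still shows 0.358 M of reagent, the limiting reagent of that charge. Yet the target rose by 0.0130 M over the last interval, against 0.115 M over the first. That leftover is the puzzle the readings must explain.

| flask | substrate | reagent | target | time |
|---|---|---|---|---|
| teal | 0.800 M | 0.640 M |  |  |
| ochre | 0.400 M | 0.240 M |  |  |
| green | 0.800 M | 0.640 M | 0.400 M |  |
| grey | 0.800 M | 0.640 M |  | 9.0 h |

| run | time / h | [target] / M |
|---|---|---|
| teal run | 0.72 | 0.115 |
| teal run | 1.4 | 0.182 |
| teal run | 2.2 | 0.247 |
| teal run | 2.9 | 0.269 |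
| teal run | 3.6 | 0.282 |
| ochre run | 0.72 | 0.020 |
| ochre run | 1.4 | 0.039 |
| ochre run | 2.2 | 0.059 |
| ochre run | 2.9 | 0.068 |
| ochre run | 3.6 | 0.088 |
| green run | 0.72 | 0.477 |
| green run | 1.4 | 0.531 |
| green run | 2.2 | 0.548 |
| green run | 2.9 | 0.570 |
| green run | 3.6 | 0.572 |

(scatter of a reading: 0.004 M)

- Overall: substrate + reagent -> target.
- Constant volume, constant temperature.
- "The second partner" is reagent.

- target in the grey run at 9.0 h, as a share of the substrate charged

Read the teal column against the green one. Both flasks start with the same substrate and reagent, and green also starts with 0.400 M of target. Over the first 0.72 h, the green flask gains 0.0770 M of target, less than the 0.115 M gained by the teal flask. Target already present therefore goes with a lower net rate. As the flask runs, that drag should grow with the target while the making falls with its partners, so the net rate drifts towards zero.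

Down the green column, the last step is 0.00200 M, within the scatter of 0.004 M, so the green readings show no further climb. This gives a rule for the next flask. The stopping quotient is the target divided by the product of substrate and reagent, each reckoned as charge minus target gained, where the climb ends (an apparent equilibrium constant). The last green reading gives 1.95 M⁻¹. The last teal reading gives 1.52 M⁻¹, lower than that, and the teal readings are still rising.

The grey flask has the teal charge and a long time. Setting its quotient equal to the green value gives 1.95 M as the sum term of the quadratic, then 0.312 M of target, or 39.0 % of the substrate charged.

The forecast stands at 38.9 %, reasoning that “This points to a reversible reaction”.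

The grey flask gives 37.2 %.

    substrate + reagent → target + by-product (0.3960 M⁻¹ h⁻¹)
    target + reagent → side product (0.08100 M⁻¹ h⁻¹)
    target → decomposed product (0.06336 h⁻¹)

The grey flask holds 0.298 M of target at 9.0 h, a quotient of 1.73 M⁻¹, lower than the green reading. That level is no equilibrium, since the passing of target into decomposed product holds the grey target down. The grey run without that step reaches 54.6 % of the substrate charged instead of 37.2 %, and its target of 0.437 M gives a quotient of 5.94 M⁻¹, higher than the green reading.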